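**Plan**
- Retrosynthesis: cut the aryl ester C–O bond at C4 (azulene locants), then the C8a–C1 bond of the cyclopentane by a retro-[3,3] shift to an 8-vinylbicyclo[3.2.1]oct-6-en-8-ol, then the C8–vinyl bond, the two-carbon bridge (back to a propargyl group) and the cyclohexanone (back to benzyl acetoacetate and crotonaldehyde).
- Forward ring order: cyclohexanone (Michael/aldol), then the bicyclo[3.2.1]octenone (gold-catalysed closure of the two-carbon bridge), then an anionic oxy-Cope shift that opens the bridged six-membered ring to the cycloheptene and closes the cyclopentanone at the quaternary carbon, then isopropyl addition, enone formation, reduction and acylation.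
- Enabling feature: in the bicycle the C8 alkoxide sits between the ester-bearing bridgehead C1 and the C6(Me)=C7 bridge, a 3-oxido-1,5-diene locked in a boat; the ester makes C1–C8 the bond that breaks.
- Stereochemistry: the organocatalytic Michael step sets one methyl-bearing centre, which steers the quaternary bridgehead (alkylation anti to methyl); the sigmatropic shift transcribes the bridgeheads into C3a/C8a (cis fusion); C3 and C4 follow from convex-face attack; the relay methyl centre and the other temporary centres are erased.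

Key step: step 7

Remark: locants are cyclohexane numbering for 4–6, bicyclo[3.2.1]octane numbering for 7–10 and azulene numbering from 11 on; C1 of 4, the oxygen-bearing C4 of 4–15 and C7 of 14 are carried as epimer mixtures and left undefined in the SMILES because all are erased later.

Step 1
Reactants: 1 benzyl 3-oxobutanoate; 2 (E)-but-2-enal
Product: 4 benzyl (6S)-4-hydroxy-6-methyl-2-oxocyclohexane-1-carboxylate, via Michael adduct 3 (not isolated)
Conditions: (R)-α,α-diphenylprolinol trimethylsilyl ether (10 mol %), PhCO2H (10 mol %), toluene, 0 °C to rt; then DBU (0.2 equiv), CH2Cl2, 0 °C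
Reagents that add atoms: none
Why: Iminium activation of the enal by the (R)-configured amine shields one face, so the β-keto ester should add to give the (S)-methyl centre of 3, and base then closes the ring by aldol addition of the methyl ketone to the aldehyde (asymmetric organocatalytic Michael/aldol domino).

Step 2
Reactants: 4 benzyl (6S)-4-hydroxy-6-methyl-2-oxocyclohexane-1-carboxylate
Product: 5 benzyl (1S,6S)-4-hydroxy-6-methyl-2-oxo-1-(prop-2-yn-1-yl)cyclohexane-1-carboxylate
Conditions: HC≡CCH2Br, K2CO3, acetone, rt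
Reagents that add atoms: propargyl bromide, C#CCBr
Why: C-alkylation of the β-keto ester enolate should occur anti to the adjacent C6 methyl group, which sets the quaternary centre C1 with propargyl trans to methyl and erases the C1 epimer mixture.

Step 3
Reactants: 5 benzyl (1S,6S)-4-hydroxy-6-methyl-2-oxo-1-(prop-2-yn-1-yl)cyclohexane-1-carboxylate
Product: 6 benzyl (1S,6S)-2,4-bis(tert-butyldimethylsilyloxy)-6-methyl-1-(prop-2-yn-1-yl)cyclohex-2-ene-1-carboxylate
Conditions: TBSOTf (2.5 equiv), Et3N, CH2Cl2, −78 to 0 °C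
Reagents that add atoms: tert-butyldimethylsilyl trifluoromethanesulfonate, CC(C)(C)[Si](C)(C)OS(=O)(=O)C(F)(F)F
Why: The silyl triflate silylates the secondary alcohol and, by soft enolisation toward C3 (the only enolisable side of the ketone), forms the silyl enol ether; no stereocentre is created.

Step 4
Reactants: 6 benzyl (1S,6S)-2,4-bis(tert-butyldimethylsilyloxy)-6-methyl-1-(prop-2-yn-1-yl)cyclohex-2-ene-1-carboxylate
Product: 7 benzyl (1S,2S,5S)-4-(tert-butyldimethylsilyloxy)-2-methyl-6-methylidene-8-oxobicyclo[3.2.1]octane-1-carboxylate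
Conditions: [Au{P(tBu)2(biphenyl-2-yl)}(NCMe)]SbF6 (3 mol %), MeOH (2 equiv), CH2Cl2, rt
Reagents that add atoms: none
Why: The cationic gold complex activates the alkyne for 5-exo-dig attack by the enol ether carbon (gold-catalysed Conia-ene-type carbocyclisation of a silyl enol ether); the new bridgehead C5 can only form with the axial propargyl arm bridging cis, and methanol takes up the silyl group and protonates the vinyl–gold bond.

Step 5
Reactants: 7 benzyl (1S,2S,5S)-4-(tert-butyldimethylsilyloxy)-2-methyl-6-methylidene-8-oxobicyclo[3.2.1]octane-1-carboxylate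
Product: 8 benzyl (1R,2S,5S)-4-(tert-butyldimethylsilyloxy)-2,6-dimethyl-8-oxobicyclo[3.2.1]oct-6-ene-1-carboxylate
Conditions: RhCl3·3H2O (5 mol %), EtOH, 70 °C
Reagents that add atoms: none
Why: Metal-hydride olefin isomerisation should move the exocyclic double bond to the trisubstituted C6=C7 position, the only endocyclic position open because C5 is a bridgehead; no stereocentre changes.

Step 6
Reactants: 8 benzyl (1R,2S,5S)-4-(tert-butyldimethylsilyloxy)-2,6-dimethyl-8-oxobicyclo[3.2.1]oct-6-ene-1-carboxylate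
Product: 9 benzyl (1R,2S,5S,8R)-4-(tert-butyldimethylsilyloxy)-8-ethenyl-8-hydroxy-2,6-dimethylbicyclo[3.2.1]oct-6-ene-1-carboxylate
Conditions: CH2=CHMgBr, CeCl3, THF, −78 °C
Reagents that add atoms: vinylmagnesium bromide, C=C[Mg]Br
Why: The organocerium reagent adds 1,2 to the strained bridging ketone in preference to the ester, from the face of the C6=C7 bridge because the other face is screened by the axial C2 methyl group, which sets C8 with the vinyl group syn to the olefin bridge.

Step 7
Reactants: 9 benzyl (1R,2S,5S,8R)-4-(tert-butyldimethylsilyloxy)-8-ethenyl-8-hydroxy-2,6-dimethylbicyclo[3.2.1]oct-6-ene-1-carboxylate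
Product: 12 benzyl (3aS,6S,8aS)-4-(tert-butyldimethylsilyloxy)-6,8a-dimethyl-3-oxo-1,2,3,3a,4,5,6,8a-octahydroazulene-7-carboxylate, via potassium alkoxide 10 (not isolated), via potassium enolate 11 (not isolated)
Conditions: KH, 18-crown-6, THF, 0 °C to rt; then aq NH4Cl
Reagents that add atoms: none
Why: Deprotonation gives alkoxide 10, a 3-oxido-1,5-diene (C6=C7–C1–C8(O−)–CH=CH2) held in a boat by the bicycle, which undergoes the anionic oxy-Cope [3,3] shift: C1–C8 breaks while the vinyl terminus bonds to C6, giving enolate 11 and, on protonation, ketone 12. The closest known reaction type is the anionic oxy-Cope rearrangement of 7-vinylnorbornen-7-ols and 2-vinylbicyclo[2.2.2]octenols to cis-fused bicyclic ketones. The cyclopentanone closes by suprafacial bond formation between the vinyl CH2 and the methyl-bearing olefin carbon (new C8a–C1 bond), formally a 5-endo vinylogous Michael closure that the six-centre boat transition state permits, while the bridged six-membered ring opens to the cycloheptene. The new quaternary centre C8a is set by the bridgehead that becomes C3a: the vinyl group on C8 can reach only the olefin face syn to C8, so the new bond and the C3a–C3 bond are cis and methyl and hydrogen end on the same face of a cis ring fusion. The step needs C1–C8 to break and not C5–C8 (bonding at the substituted olefin carbon C6, not at C7); the benzyl ester on C1 secures this because cleavage on that side develops ester-dienolate (retro-aldol) character, whereas C5 has no stabilising group. It also needs the vinyl group syn to the C6=C7 bridge, which step 6 provides.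

Step 8
Reactants: 12 benzyl (3aS,6S,8aS)-4-(tert-butyldimethylsilyloxy)-6,8a-dimethyl-3-oxo-1,2,3,3a,4,5,6,8a-octahydroazulene-7-carboxylate
Product: 13 benzyl (3R,3aS,6S,8aS)-4-(tert-butyldimethylsilyloxy)-3-hydroxy-6,8a-dimethyl-3-(propan-2-yl)-1,2,3,3a,4,5,6,8a-octahydroazulene-7-carboxylate
Conditions: iPrMgCl, CeCl3, THF, −78 to 0 °C
Reagents that add atoms: isopropylmagnesium chloride, CC(C)[Mg]Cl
Why: Organocerium 1,2-addition to the cyclopentanone (faster than attack on the hindered unsaturated ester) should occur from the convex face, anti to the C3a–C4 bond, placing isopropyl cis to H-3a and the hydroxyl on the concave face.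

Step 9
Reactants: 13 benzyl (3R,3aS,6S,8aS)-4-(tert-butyldimethylsilyloxy)-3-hydroxy-6,8a-dimethyl-3-(propan-2-yl)-1,2,3,3a,4,5,6,8a-octahydroazulene-7-carboxylate
Product: 14 (3R,3aS,6S,8aS)-4-(tert-butyldimethylsilyloxy)-3-hydroxy-6,8a-dimethyl-3-(propan-2-yl)decahydroazulene-7-carboxylic acid
Conditions: H2 (1 atm), Pd/C, EtOAc, rt
Reagents that add atoms: none
Why: Heterogeneous hydrogenation saturates the conjugated C7=C8 double bond and cleaves the benzyl ester by hydrogenolysis in one operation; the new C7 centre is irrelevant because it is removed in step 10.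

Step 10
Reactants: 14 (3R,3aS,6S,8aS)-4-(tert-butyldimethylsilyloxy)-3-hydroxy-6,8a-dimethyl-3-(propan-2-yl)decahydroazulene-7-carboxylic acid
Product: 15 (3R,3aS,6R,8aR)-4-(tert-butyldimethylsilyloxy)-6,8a-dimethyl-3-(propan-2-yl)decahydroazulen-3-ol
Conditions: 9-mesityl-10-methylacridinium BF4 (5 mol %), PhSSPh (10 mol %), iPr2NEt (20 mol %), CF3CH2OH, blue LEDs, rt
Reagents that add atoms: none
Why: Photoredox hydrodecarboxylation (oxidation of the carboxylate, loss of CO2, hydrogen-atom transfer from thiophenol) removes the carboxyl group that served as the activating group, leaving C7 as CH2.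

Step 11
Reactants: 15 (3R,3aS,6R,8aR)-4-(tert-butyldimethylsilyloxy)-6,8a-dimethyl-3-(propan-2-yl)decahydroazulen-3-ol
Product: 16 (3R,3aS,6R,8aR)-6,8a-dimethyl-3-(propan-2-yl)decahydroazulene-3,4-diol
Conditions: Bu4NF, THF, 50 °C
Reagents that add atoms: none
Why: Fluoride cleaves the secondary silyl ether; no stereocentre changes.

Step 12
Reactants: 16 (3R,3aS,6R,8aR)-6,8a-dimethyl-3-(propan-2-yl)decahydroazulene-3,4-diol
Product: 17 (3R,3aR,8aR)-3-hydroxy-6,8a-dimethyl-3-(propan-2-yl)-2,3,3a,7,8,8a-hexahydroazulen-4(1H)-one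
Conditions: IBX (4 equiv), DMSO/PhF, 75 °C
Reagents that add atoms: none
Why: IBX oxidises the secondary alcohol to the ketone and then dehydrogenates it to the enone; the double bond can form only toward C5–C6 because C3a has no β-hydrogen (C3 and C8a are fully substituted), which also erases the relay methyl stereocentre and the C4 epimer mixture.

Step 13
Reactants: 17 (3R,3aR,8aR)-3-hydroxy-6,8a-dimethyl-3-(propan-2-yl)-2,3,3a,7,8,8a-hexahydroazulen-4(1H)-one
Product: 18 (3R,3aS,4R,8aR)-6,8a-dimethyl-3-(propan-2-yl)-1,2,3,3a,4,7,8,8a-octahydroazulene-3,4-diol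
Conditions: NaBH4, CeCl3·7H2O, MeOH, −78 °C
Reagents that add atoms: none
Why: Luche 1,2-reduction; hydride should enter from the convex face, anti to the C3a–C3 bond, giving the (4R)-alcohol cis to the C3 hydroxyl.

Step 14
Reactants: 19 3-hydroxy-4-methoxybenzoic acid
Product: 21 3-(tert-butyldimethylsilyloxy)-4-methoxybenzoic acid, via silyl ester 20 (not isolated)
Conditions: TBSCl (2.5 equiv), imidazole, DMF, rt; then AcOH/THF/H2O, rt
Reagents that add atoms: tert-butyldimethylsilyl chloride, CC(C)(C)[Si](C)(C)Cl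
Why: Both acidic groups are silylated and the labile silyl ester is then hydrolysed selectively, leaving the phenol protected.

Step 15
Reactants: 18 (3R,3aS,4R,8aR)-6,8a-dimethyl-3-(propan-2-yl)-1,2,3,3a,4,7,8,8a-octahydroazulene-3,4-diol; 21 3-(tert-butyldimethylsilyloxy)-4-methoxybenzoic acid
Product: 22 (3R,3aS,4R,8aR)-3-hydroxy-6,8a-dimethyl-3-(propan-2-yl)-1,2,3,3a,4,7,8,8a-octahydroazulen-4-yl 3-(tert-butyldimethylsilyloxy)-4-methoxybenzoate
Conditions: DCC, DMAP (cat.), CH2Cl2, 0 °C to rt
Reagents that add atoms: none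
Why: Steglich esterification acylates the secondary allylic alcohol with retention at C4, the tertiary alcohol being too hindered to react.

Step 16
Reactants: 22 (3R,3aS,4R,8aR)-3-hydroxy-6,8a-dimethyl-3-(propan-2-yl)-1,2,3,3a,4,7,8,8a-octahydroazulen-4-yl 3-(tert-butyldimethylsilyloxy)-4-methoxybenzoate
Product: 23 (3R,3aS,4R,8aR)-3-hydroxy-6,8a-dimethyl-3-(propan-2-yl)-1,2,3,3a,4,7,8,8a-octahydroazulen-4-yl 3-hydroxy-4-methoxybenzoate
Conditions: Bu4NF, AcOH, THF, 0 °C
Reagents that add atoms: none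
Why: Buffered fluoride removes the aryl silyl ether without touching the allylic ester.

**Compound list**
1 | benzyl 3-oxobutanoate | CC(=O)CC(=O)OCc1ccccc1 | starting material
2 | (E)-but-2-enal | C/C=C/C=O | starting material
3 | benzyl (3S)-2-acetyl-3-methyl-5-oxopentanoate | CC(=O)C(C(=O)OCc1ccccc1)[C@@H](C)CC=O | intermediate
4 | benzyl (6S)-4-hydroxy-6-methyl-2-oxocyclohexane-1-carboxylate | O=C1CC(O)C[C@H](C)C1C(=O)OCc2ccccc2 | intermediate
5 | benzyl (1S,6S)-4-hydroxy-6-methyl-2-oxo-1-(prop-2-yn-1-yl)cyclohexane-1-carboxylate | O=C1CC(O)C[C@H](C)[C@]1(CC#C)C(=O)OCc2ccccc2 | intermediate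
6 | benzyl (1S,6S)-2,4-bis(tert-butyldimethylsilyloxy)-6-methyl-1-(prop-2-yn-1-yl)cyclohex-2-ene-1-carboxylate | CC(C)(C)[Si](C)(C)OC1=CC(O[Si](C)(C)C(C)(C)C)C[C@H](C)[C@]1(CC#C)C(=O)OCc2ccccc2 | intermediate
7 | benzyl (1S,2S,5S)-4-(tert-butyldimethylsilyloxy)-2-methyl-6-methylidene-8-oxobicyclo[3.2.1]octane-1-carboxylate | O=C1[C@@H]2C(O[Si](C)(C)C(C)(C)C)C[C@H](C)[C@@]1(C(=O)OCc3ccccc3)CC2=C | intermediate
8 | benzyl (1R,2S,5S)-4-(tert-butyldimethylsilyloxy)-2,6-dimethyl-8-oxobicyclo[3.2.1]oct-6-ene-1-carboxylate | O=C1[C@@H]2C(O[Si](C)(C)C(C)(C)C)C[C@H](C)[C@@]1(C(=O)OCc3ccccc3)C=C2C | intermediate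
9 | benzyl (1R,2S,5S,8R)-4-(tert-butyldimethylsilyloxy)-8-ethenyl-8-hydroxy-2,6-dimethylbicyclo[3.2.1]oct-6-ene-1-carboxylate | O[C@]1(C=C)[C@@H]2C(O[Si](C)(C)C(C)(C)C)C[C@H](C)[C@@]1(C(=O)OCc3ccccc3)C=C2C | intermediate
10 | potassium alkoxide of 9 | [K+].[O-][C@]1(C=C)[C@@H]2C(O[Si](C)(C)C(C)(C)C)C[C@H](C)[C@@]1(C(=O)OCc3ccccc3)C=C2C | intermediate
11 | potassium enolate of 12 | [K+].[O-]C1=CC[C@@]2(C)C=C(C(=O)OCc3ccccc3)[C@@H](C)CC(O[Si](C)(C)C(C)(C)C)[C@@H]12 | intermediate
12 | benzyl (3aS,6S,8aS)-4-(tert-butyldimethylsilyloxy)-6,8a-dimethyl-3-oxo-1,2,3,3a,4,5,6,8a-octahydroazulene-7-carboxylate | O=C1CC[C@@]2(C)C=C(C(=O)OCc3ccccc3)[C@@H](C)CC(O[Si](C)(C)C(C)(C)C)[C@@H]12 | intermediate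
13 | benzyl (3R,3aS,6S,8aS)-4-(tert-butyldimethylsilyloxy)-3-hydroxy-6,8a-dimethyl-3-(propan-2-yl)-1,2,3,3a,4,5,6,8a-octahydroazulene-7-carboxylate | CC(C)[C@]1(O)CC[C@@]2(C)C=C(C(=O)OCc3ccccc3)[C@@H](C)CC(O[Si](C)(C)C(C)(C)C)[C@@H]12 | intermediate
14 | (3R,3aS,6S,8aS)-4-(tert-butyldimethylsilyloxy)-3-hydroxy-6,8a-dimethyl-3-(propan-2-yl)decahydroazulene-7-carboxylic acid | CC(C)[C@]1(O)CC[C@@]2(C)CC(C(=O)O)[C@@H](C)CC(O[Si](C)(C)C(C)(C)C)[C@@H]12 | intermediate
15 | (3R,3aS,6R,8aR)-4-(tert-butyldimethylsilyloxy)-6,8a-dimethyl-3-(propan-2-yl)decahydroazulen-3-ol | CC(C)[C@]1(O)CC[C@@]2(C)CC[C@@H](C)CC(O[Si](C)(C)C(C)(C)C)[C@@H]12 | intermediate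
16 | (3R,3aS,6R,8aR)-6,8a-dimethyl-3-(propan-2-yl)decahydroazulene-3,4-diol | CC(C)[C@]1(O)CC[C@@]2(C)CC[C@@H](C)CC(O)[C@@H]12 | intermediate
17 | (3R,3aR,8aR)-3-hydroxy-6,8a-dimethyl-3-(propan-2-yl)-2,3,3a,7,8,8a-hexahydroazulen-4(1H)-one | CC(C)[C@]1(O)CC[C@@]2(C)CCC(C)=CC(=O)[C@@H]12 | intermediate
18 | (3R,3aS,4R,8aR)-6,8a-dimethyl-3-(propan-2-yl)-1,2,3,3a,4,7,8,8a-octahydroazulene-3,4-diol | CC(C)[C@]1(O)CC[C@@]2(C)CCC(C)=C[C@@H](O)[C@@H]12 | intermediate
19 | 3-hydroxy-4-methoxybenzoic acid | COc1ccc(C(=O)O)cc1O | starting material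
20 | tert-butyldimethylsilyl 3-(tert-butyldimethylsilyloxy)-4-methoxybenzoate | COc1ccc(C(=O)O[Si](C)(C)C(C)(C)C)cc1O[Si](C)(C)C(C)(C)C | intermediate
21 | 3-(tert-butyldimethylsilyloxy)-4-methoxybenzoic acid | COc1ccc(C(=O)O)cc1O[Si](C)(C)C(C)(C)C | intermediate
22 | (3R,3aS,4R,8aR)-3-hydroxy-6,8a-dimethyl-3-(propan-2-yl)-1,2,3,3a,4,7,8,8a-octahydroazulen-4-yl 3-(tert-butyldimethylsilyloxy)-4-methoxybenzoate | COc1ccc(C(=O)O[C@@H]2C=C(C)CC[C@]3(C)CC[C@@](O)(C(C)C)[C@H]23)cc1O[Si](C)(C)C(C)(C)C | intermediate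
23 | (3R,3aS,4R,8aR)-3-hydroxy-6,8a-dimethyl-3-(propan-2-yl)-1,2,3,3a,4,7,8,8a-octahydroazulen-4-yl 3-hydroxy-4-methoxybenzoate | COc1ccc(C(=O)O[C@@H]2C=C(C)CC[C@]3(C)CC[C@@](O)(C(C)C)[C@H]23)cc1O | target

Total steps: 16. Longest linear sequence: 15 (steps 1–13, 15, 16).

**Steps most likely to fail**

Step 7. The alkoxide may fragment by retro-aldol cleavage of C1–C8 faster than the new C–C bond forms, so that the opened ester dienolate recloses at the wrong carbon (a net 1,3-shift) or the path through the other bridgehead competes. The fallback leaves the anionic manifold. Starting from 9, the tertiary alcohol is capped with Me3SiOTf/2,6-lutidine to give benzyl (1R,2S,5S,8R)-4-(tert-butyldimethylsilyloxy)-8-ethenyl-2,6-dimethyl-8-(trimethylsilyloxy)bicyclo[3.2.1]oct-6-ene-1-carboxylate F1. Heating F1 in o-dichlorobenzene at about 200 °C should bring about the neutral, concerted siloxy-Cope shift, in which no free enolate can escape, to the silyl enol ether benzyl (3aS,6S,8aS)-4-(tert-butyldimethylsilyloxy)-6,8a-dimethyl-3-(trimethylsilyloxy)-1,3a,4,5,6,8a-hexahydroazulene-7-carboxylate F2. K2CO3 in MeOH then releases ketone 12, where the route is rejoined.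

Step 5. The double-bond migration may stop at an unfavourable exocyclic/endocyclic equilibrium, or the medium may cause desilylation or a skeletal shift of the bridged ketone. The fallback avoids any isomerisation. Starting from 4, electrophilic C-alkynylation of the β-keto ester with 1-(prop-1-yn-1-yl)-1,2-benziodoxol-3(1H)-one and tetramethylguanidine should give benzyl (1R,6S)-4-hydroxy-6-methyl-2-oxo-1-(prop-1-yn-1-yl)cyclohexane-1-carboxylate F3. Bis-silylation as in step 3 gives benzyl (1R,6S)-2,4-bis(tert-butyldimethylsilyloxy)-6-methyl-1-(prop-1-yn-1-yl)cyclohex-2-ene-1-carboxylate F4. The gold complex of step 4 then closes the ring in the 5-endo-dig mode, which puts the double bond inside the ring and delivers 8 directly.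

Step 1. The aldol ring closure may not stop at the β-hydroxy ketone (loss of water), or the methyl ketone may not enolise under the mild base. The fallback accepts the elimination and re-installs the oxygen. Starting from 3 (made as in step 1), TsOH in toluene at 80 °C completes the aldol condensation to benzyl (6S)-6-methyl-2-oxocyclohex-3-ene-1-carboxylate F5. Copper-catalysed conjugate borylation (CuCl, NaOtBu, a bisphosphine, bis(pinacolato)diboron, MeOH) gives benzyl (6S)-6-methyl-2-oxo-4-(4,4,5,5-tetramethyl-1,3,2-dioxaborolan-2-yl)cyclohexane-1-carboxylate F6. Oxidation with NaBO3 returns to 4.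

Further compounds
F1 | step 7 | benzyl (1R,2S,5S,8R)-4-(tert-butyldimethylsilyloxy)-8-ethenyl-2,6-dimethyl-8-(trimethylsilyloxy)bicyclo[3.2.1]oct-6-ene-1-carboxylate | C[Si](C)(C)O[C@]1(C=C)[C@@H]2C(O[Si](C)(C)C(C)(C)C)C[C@H](C)[C@@]1(C(=O)OCc3ccccc3)C=C2C
F2 | step 7 | benzyl (3aS,6S,8aS)-4-(tert-butyldimethylsilyloxy)-6,8a-dimethyl-3-(trimethylsilyloxy)-1,3a,4,5,6,8a-hexahydroazulene-7-carboxylate | C[Si](C)(C)OC1=CC[C@@]2(C)C=C(C(=O)OCc3ccccc3)[C@@H](C)CC(O[Si](C)(C)C(C)(C)C)[C@@H]12
F3 | step 5 | benzyl (1R,6S)-4-hydroxy-6-methyl-2-oxo-1-(prop-1-yn-1-yl)cyclohexane-1-carboxylate | O=C1CC(O)C[C@H](C)[C@]1(C#CC)C(=O)OCc2ccccc2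
F4 | step 5 | benzyl (1R,6S)-2,4-bis(tert-butyldimethylsilyloxy)-6-methyl-1-(prop-1-yn-1-yl)cyclohex-2-ene-1-carboxylate | CC(C)(C)[Si](C)(C)OC1=CC(O[Si](C)(C)C(C)(C)C)C[C@H](C)[C@]1(C#CC)C(=O)OCc2ccccc2
F5 | step 1 | benzyl (6S)-6-methyl-2-oxocyclohex-3-ene-1-carboxylate | O=C1C=CC[C@H](C)C1C(=O)OCc2ccccc2
F6 | step 1 | benzyl (6S)-6-methyl-2-oxo-4-(4,4,5,5-tetramethyl-1,3,2-dioxaborolan-2-yl)cyclohexane-1-carboxylate | O=C1CC(B2OC(C)(C)C(C)(C)O2)C[C@H](C)C1C(=O)OCc3ccccc3
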